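**Retrosynthetic overview**

1. Pyran ring (formed last): O2–C3 bond by 6-endo oxa-Michael addition of the C1 hydroxyl to a 3-alkynyl-2-chlorocyclohexenone; the C4–C4a bond comes from a conjugate alkynylation/re-oxidation that joins core and side chain.
2. Carbocycle (formed second): an all-cis triol ketone from hydroxyl-directed dihydroxylation of (R)-4-(hydroxymethyl)-2-methylcyclohexenone, which comes from an organocatalytic Michael/aldol annulation of 3-silyloxypropanal with ethyl vinyl ketone.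
3. Side chain: (E)-enynol by hydroxyl-directed reduction of a diynol, made by chelation-controlled diynyl addition to 1-[(2S,3S)-3-methyloxolan-2-yl]ethanone.
4. Oxolane ring (formed first, key step): ring expansion of (S)-2-methyloxetane with ethyl diazoacetate through an oxonium ylide [1,2]-shift; the retained oxetane stereocentre then fixes oxolane C2 and, through it, the carbinol centre.

Assumption: 1, 4, 9, 14 and 15 are bought as such; core atoms are numbered as in the target isochromenone (C1 to C8a).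

**Step 1**
Reactants: 1 (S)-butane-1,3-diol
Product: 3 (S)-2-methyloxetane, via tosylate 2 (not isolated)
Conditions: TsCl (1.0 equiv), pyridine, CH2Cl2, −20 °C; then KOt-Bu (1.2 equiv), DMSO, 25 °C, product distilled out
Reagents that add atoms: 4-toluenesulfonyl chloride Cc1ccc(cc1)S(Cl)(=O)=O (atoms carried only in 2)
Why: Selective sulfonylation of the primary hydroxyl followed by 4-exo-tet intramolecular Williamson etherification by the secondary alkoxide forms the oxetane without touching the carbinol stereocentre.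

**Step 2**
Reactants: 3 (S)-2-methyloxetane (3 equiv); 4 ethyl diazoacetate
Product: 6 ethyl (2S,3S)-3-methyloxolane-2-carboxylate, via cis-ester 5 (not isolated)
Conditions: [Cu(MeCN)4]PF6 (2 mol%), 4,4′-di-tert-butyl-2,2′-bipyridine (2.2 mol%), 4 added over 6 h, CH2Cl2, 40 °C; then NaOEt (0.2 equiv), EtOH, 50 °C
Reagents that add atoms: none
Why: Proposed new method: a cationic monovalent copper carbene from 4 is captured by the oxetane oxygen to give an oxonium ylide, and strain release drives a Stevens-type [1,2]-shift of the more substituted ring carbon (C2, better radical-stabilising than C4) within a tight radical pair, so the methyl-bearing centre migrates with retention and becomes C3 (S) while ethoxide equilibrates the new ester-bearing C2 to the more stable trans (2S) isomer; the closest known reaction is the copper-catalysed oxonium-ylide ring expansion of 2-aryl and 2-alkynyl oxetanes with diazoacetates, not yet shown for an unactivated 2-alkyl oxetane.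

**Step 3**
Reactants: 6 ethyl (2S,3S)-3-methyloxolane-2-carboxylate
Product: 8 1-[(2S,3S)-3-methyloxolan-2-yl]ethan-1-one, via Weinreb amide 7 (not isolated)
Conditions: MeNHOMe·HCl (1.5 equiv), i-PrMgCl (3.0 equiv), THF, −20 °C; then MeMgBr (2.0 equiv), 0 °C; aq. NH4Cl
Reagents that add atoms: N,O-dimethylhydroxylamine hydrochloride CNOC.Cl (atoms carried only in 7); methylmagnesium bromide C[Mg]Br
Why: One-pot Weinreb amidation and Grignard addition stops at the ketone through the stable magnesium chelate; the epimerisable C2 stays in its thermodynamic trans configuration.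

**Step 4**
Reactants: 8 1-[(2S,3S)-3-methyloxolan-2-yl]ethan-1-one; 9 1,4-bis(trimethylsilyl)buta-1,3-diyne
Product: 11 (2S)-2-[(2S,3S)-3-methyloxolan-2-yl]-6-(trimethylsilyl)hexa-3,5-diyn-2-ol, via lithio-diyne 10 (not isolated)
Conditions: 9, MeLi·LiBr (1.0 equiv), Et2O, 23 °C; MgBr2·OEt2 (1.2 equiv); then 8, Et2O/CH2Cl2, −78 °C
Reagents that add atoms: none
Why: Mono-desilylation gives the diynyl nucleophile, whose magnesium form adds under Cram-chelate control (Mg bridging ring oxygen and carbonyl) from the face of the C2 hydrogen, anti to C3, which sets the (S)-carbinol.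

**Step 5**
Reactants: 11 (2S)-2-[(2S,3S)-3-methyloxolan-2-yl]-6-(trimethylsilyl)hexa-3,5-diyn-2-ol
Product: 13 (2S,3E)-2-[(2S,3S)-3-methyloxolan-2-yl]hex-3-en-5-yn-2-ol, via silyl enynol 12 (not isolated)
Conditions: NaAlH2(OCH2CH2OMe)2 (2.5 equiv), THF, 0 → 23 °C; then K2CO3, MeOH, 23 °C
Reagents that add atoms: none
Why: Alkoxide-directed trans-hydroalumination reduces only the propargylic alkyne to the (E)-alkene and leaves the remote silyl alkyne, which is then freed by methanolysis.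

**Step 6**
Reactants: 14 3-[(tert-butyldimethylsilyl)oxy]propanal; 15 pent-1-en-3-one
Product: 18 (4R)-4-(hydroxymethyl)-2-methylcyclohex-2-en-1-one, via keto-aldehyde 16 (not isolated), via silyl enone 17 (not isolated)
Conditions: (S)-2-[methoxy(diphenyl)methyl]pyrrolidine (5 mol%), ethyl 3,4-dihydroxybenzoate (20 mol%), neat, 4 °C; then TsOH·H2O (0.2 equiv), PhMe, 60 °C; then MeOH, 23 °C
Reagents that add atoms: none
Why: Enamine-catalysed Michael addition, in which the diarylprolinol ether shields one enamine face and sets C8a, is followed by acid-catalysed intramolecular aldol condensation (Robinson-type annulation) and acid methanolysis of the silyl ether.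

**Step 7**
Reactants: 18 (4R)-4-(hydroxymethyl)-2-methylcyclohex-2-en-1-one
Product: 20 (2R,3R,4S)-2,3-dihydroxy-4-(hydroxymethyl)-2-methylcyclohexan-1-one, via osmate ester 19 (not isolated)
Conditions: OsO4 (1.05 equiv), Me2NCH2CH2NMe2 (1.1 equiv), CH2Cl2, −78 °C; then aq. Na2SO3, THF, 23 °C
Reagents that add atoms: osmium tetroxide O=[Os](=O)(=O)=O
Why: Hydrogen-bond-directed dihydroxylation: the homoallylic hydroxyl delivers the diamine-bound OsO4 to the alkene face syn to CH2OH, which gives the all-cis triol and sets C7 and C8.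

**Step 8**
Reactants: 20 (2R,3R,4S)-2,3-dihydroxy-4-(hydroxymethyl)-2-methylcyclohexan-1-one
Product: 21 (2R,3R,4S)-2-methyl-2,3-bis[(triethylsilyl)oxy]-4-{[(triethylsilyl)oxy]methyl}cyclohexan-1-one
Conditions: Et3SiOTf (4 equiv), 2,6-lutidine (6 equiv), CH2Cl2, −78 → 23 °C
Reagents that add atoms: triethylsilyl trifluoromethanesulfonate CC[Si](CC)(CC)OS(=O)(=O)C(F)(F)F
Why: Exhaustive silylation with the silyl triflate protects primary, secondary and tertiary hydroxyls as fluoride-labile ethers; no stereocentre is affected.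

**Step 9**
Reactants: 21 (2R,3R,4S)-2-methyl-2,3-bis[(triethylsilyl)oxy]-4-{[(triethylsilyl)oxy]methyl}cyclohexan-1-one
Product: 22 (4S,5R,6R)-6-methyl-5,6-bis[(triethylsilyl)oxy]-4-{[(triethylsilyl)oxy]methyl}cyclohex-2-en-1-one
Conditions: LiN(i-Pr)2 (1.2 equiv), THF, −78 °C; then PhS(Cl)=N-t-Bu (1.3 equiv), −78 °C
Reagents that add atoms: none
Why: Mukaiyama dehydrogenation: only C5 is enolisable (C7 is quaternary), and the enolate is sulfenylated and undergoes syn-elimination at low temperature to the C4a=C5 enone.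

**Step 10**
Reactants: 22 (4S,5R,6R)-6-methyl-5,6-bis[(triethylsilyl)oxy]-4-{[(triethylsilyl)oxy]methyl}cyclohex-2-en-1-one
Product: 23 (4S,5R,6R)-2-chloro-6-methyl-5,6-bis[(triethylsilyl)oxy]-4-{[(triethylsilyl)oxy]methyl}cyclohex-2-en-1-one
Conditions: PhSeCl (2.2 equiv), pyridine (3 equiv), CH2Cl2, 0 → 23 °C
Reagents that add atoms: phenylselenenyl chloride Cl[Se]c1ccccc1
Why: Pyridine-buffered α-chlorination of the enone (α-selenenylation, then chloride transfer with loss of the diselenide) places chlorine on C5 under conditions that spare the silyl ethers.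

**Step 11**
Reactants: 23 (4S,5R,6R)-2-chloro-6-methyl-5,6-bis[(triethylsilyl)oxy]-4-{[(triethylsilyl)oxy]methyl}cyclohex-2-en-1-one; 13 (2S,3E)-2-[(2S,3S)-3-methyloxolan-2-yl]hex-3-en-5-yn-2-ol (1.3 equiv)
Product: 25 (4S,5R,6R)-2-chloro-6-methyl-3-{(3E,5S)-5-[(2S,3S)-3-methyloxolan-2-yl]-5-[(trimethylsilyl)oxy]hex-3-en-1-yn-1-yl}-5,6-bis[(triethylsilyl)oxy]-4-{[(triethylsilyl)oxy]methyl}cyclohex-2-en-1-one, via silyl enol ether 24 (not isolated)
Conditions: 13, n-BuLi (2.1 equiv), THF, −78 °C; ZnBr2 (1.1 equiv), 0 °C; then 23, Me3SiOTf (2.5 equiv), Et2O, −40 → 0 °C; then Pd(OAc)2 (1.2 equiv), MeCN, 23 °C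
Reagents that add atoms: trimethylsilyl trifluoromethanesulfonate C[Si](C)(C)OS(=O)(=O)C(F)(F)F
Why: Silyl-triflate-promoted conjugate addition of the alkynylzinc to the activated chloro-enone gives a silyl enol ether, which Saegusa–Ito oxidation returns to the enone, now alkynylated at C4a; the transient C4a stereocentre is destroyed and the side-chain alkoxide is capped as its silyl ether.

**Step 12**
Reactants: 25 (4S,5R,6R)-2-chloro-6-methyl-3-{(3E,5S)-5-[(2S,3S)-3-methyloxolan-2-yl]-5-[(trimethylsilyl)oxy]hex-3-en-1-yn-1-yl}-5,6-bis[(triethylsilyl)oxy]-4-{[(triethylsilyl)oxy]methyl}cyclohex-2-en-1-one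
Product: 27 (7R,8R,8aS)-5-chloro-7,8-dihydroxy-3-{(1E,3S)-3-hydroxy-3-[(2S,3S)-3-methyloxolan-2-yl]but-1-en-1-yl}-7-methyl-1,7,8,8a-tetrahydro-6H-isochromen-6-one, via hydroxy ynone 26 (not isolated)
Conditions: Bu4NF/AcOH (1:1, 6 equiv), THF, 0 → 23 °C
Reagents that add atoms: none
Why: Buffered fluoride removes all four silyl groups and the freed C1 hydroxyl adds 6-endo-dig to the δ-carbon of the ynenone (1,6-oxa-Michael addition, protonation at C4), closing the pyran without creating or disturbing a stereocentre.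

**Compound list**

1 | (S)-butane-1,3-diol | C[C@H](O)CCO | starting material
2 | (S)-3-hydroxybutyl 4-methylbenzenesulfonate | C[C@H](O)CCOS(=O)(=O)c1ccc(C)cc1 | intermediate (not isolated)
3 | (S)-2-methyloxetane | C[C@H]1CCO1 | intermediate
4 | ethyl diazoacetate | CCOC(=O)C=[N+]=[N-] | starting material
5 | ethyl (2R,3S)-3-methyloxolane-2-carboxylate (cis epimer) | C[C@H]1CCO[C@H]1C(=O)OCC | intermediate (not isolated)
6 | ethyl (2S,3S)-3-methyloxolane-2-carboxylate (trans) | C[C@H]1CCO[C@@H]1C(=O)OCC | intermediate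
7 | (2S,3S)-N-methoxy-N,3-dimethyloxolane-2-carboxamide | C[C@H]1CCO[C@@H]1C(=O)N(C)OC | intermediate (not isolated)
8 | 1-[(2S,3S)-3-methyloxolan-2-yl]ethan-1-one | C[C@H]1CCO[C@@H]1C(C)=O | intermediate
9 | 1,4-bis(trimethylsilyl)buta-1,3-diyne | C[Si](C)(C)C#CC#C[Si](C)(C)C | starting material
10 | [4-(trimethylsilyl)buta-1,3-diyn-1-yl]lithium | [Li]C#CC#C[Si](C)(C)C | intermediate (not isolated)
11 | (2S)-2-[(2S,3S)-3-methyloxolan-2-yl]-6-(trimethylsilyl)hexa-3,5-diyn-2-ol | C[C@H]1CCO[C@@H]1[C@@](C)(O)C#CC#C[Si](C)(C)C | intermediate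
12 | (2S,3E)-2-[(2S,3S)-3-methyloxolan-2-yl]-6-(trimethylsilyl)hex-3-en-5-yn-2-ol | C[C@H]1CCO[C@@H]1[C@@](C)(O)/C=C/C#C[Si](C)(C)C | intermediate (not isolated)
13 | (2S,3E)-2-[(2S,3S)-3-methyloxolan-2-yl]hex-3-en-5-yn-2-ol | C[C@H]1CCO[C@@H]1[C@@](C)(O)/C=C/C#C | intermediate
14 | 3-[(tert-butyldimethylsilyl)oxy]propanal | O=CCCO[Si](C)(C)C(C)(C)C | starting material
15 | pent-1-en-3-one (ethyl vinyl ketone) | CCC(=O)C=C | starting material
16 | (2S)-2-{[(tert-butyldimethylsilyl)oxy]methyl}-5-oxoheptanal | O=C[C@@H](CCC(=O)CC)CO[Si](C)(C)C(C)(C)C | intermediate (not isolated)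
17 | (4R)-4-{[(tert-butyldimethylsilyl)oxy]methyl}-2-methylcyclohex-2-en-1-one | O=C1C(C)=C[C@H](CO[Si](C)(C)C(C)(C)C)CC1 | intermediate (not isolated)
18 | (4R)-4-(hydroxymethyl)-2-methylcyclohex-2-en-1-one | O=C1C(C)=C[C@H](CO)CC1 | intermediate
19 | cyclic osmate ester: 2,3-diolate of 20 on OsO2(Me2NCH2CH2NMe2), hexavalent osmium | O=C1[C@](C)(O%10)[C@H](O[Os-2]%10(=O)(=O)([N+](C)(C)CC%11)[N+]%11(C)C)[C@H](CO)CC1 | intermediate (not isolated)
20 | (2R,3R,4S)-2,3-dihydroxy-4-(hydroxymethyl)-2-methylcyclohexan-1-one (all-cis) | O=C1[C@](C)(O)[C@H](O)[C@H](CO)CC1 | intermediate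
21 | (2R,3R,4S)-2-methyl-2,3-bis[(triethylsilyl)oxy]-4-{[(triethylsilyl)oxy]methyl}cyclohexan-1-one | O=C1[C@](C)(O[Si](CC)(CC)CC)[C@H](O[Si](CC)(CC)CC)[C@H](CO[Si](CC)(CC)CC)CC1 | intermediate
22 | (4S,5R,6R)-6-methyl-5,6-bis[(triethylsilyl)oxy]-4-{[(triethylsilyl)oxy]methyl}cyclohex-2-en-1-one | O=C1[C@](C)(O[Si](CC)(CC)CC)[C@H](O[Si](CC)(CC)CC)[C@H](CO[Si](CC)(CC)CC)C=C1 | intermediate
23 | (4S,5R,6R)-2-chloro-6-methyl-5,6-bis[(triethylsilyl)oxy]-4-{[(triethylsilyl)oxy]methyl}cyclohex-2-en-1-one | O=C1[C@](C)(O[Si](CC)(CC)CC)[C@H](O[Si](CC)(CC)CC)[C@H](CO[Si](CC)(CC)CC)C=C1Cl | intermediate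
24 | trimethylsilyl enol ether of the conjugate adduct (2-chloro-1-silyloxycyclohexene, alkynyl-bearing carbon as epimer mixture, other centres as in 23) | ClC1=C(O[Si](C)(C)C)[C@](C)(O[Si](CC)(CC)CC)[C@H](O[Si](CC)(CC)CC)[C@H](CO[Si](CC)(CC)CC)C1C#C/C=C/[C@](C)(O[Si](C)(C)C)[C@H]1OCC[C@@H]1C | intermediate (not isolated)
25 | (4S,5R,6R)-2-chloro-6-methyl-3-{(3E,5S)-5-[(2S,3S)-3-methyloxolan-2-yl]-5-[(trimethylsilyl)oxy]hex-3-en-1-yn-1-yl}-5,6-bis[(triethylsilyl)oxy]-4-{[(triethylsilyl)oxy]methyl}cyclohex-2-en-1-one | O=C1[C@](C)(O[Si](CC)(CC)CC)[C@H](O[Si](CC)(CC)CC)[C@H](CO[Si](CC)(CC)CC)C(C#C/C=C/[C@](C)(O[Si](C)(C)C)[C@H]2OCC[C@@H]2C)=C1Cl | intermediate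
26 | (4S,5R,6R)-2-chloro-5,6-dihydroxy-4-(hydroxymethyl)-3-{(3E,5S)-5-hydroxy-5-[(2S,3S)-3-methyloxolan-2-yl]hex-3-en-1-yn-1-yl}-6-methylcyclohex-2-en-1-one | O=C1[C@](C)(O)[C@H](O)[C@H](CO)C(C#C/C=C/[C@](C)(O)[C@H]2OCC[C@@H]2C)=C1Cl | intermediate (not isolated)
27 | (7R,8R,8aS)-5-chloro-7,8-dihydroxy-3-{(1E,3S)-3-hydroxy-3-[(2S,3S)-3-methyloxolan-2-yl]but-1-en-1-yl}-7-methyl-1,7,8,8a-tetrahydro-6H-isochromen-6-one | C[C@H]1CCO[C@@H]1[C@@](C)(O)/C=C/C1=CC2=C(Cl)C(=O)[C@](C)(O)[C@H](O)[C@@H]2CO1 | target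

**Step count**

Total: 12 steps. Longest linear sequence: 7 steps (steps 6 to 12; the side-chain branch, steps 1 to 5 then 11 and 12, is equally long).

**Three steps most likely to fail**

Step 2 (the proposed new ring expansion). An unactivated secondary alkyl group migrates less readily than the aryl or alkynyl-substituted carbons used so far. The ylide may instead fragment by β-hydrogen transfer, the primary C4 may migrate, or the radical pair may partly lose configuration. The fallback uses known chemistry only and sets out from 4. Rh2(OAc)4-catalysed O–H insertion of 4 into the primary hydroxyl of (R)-butane-1,3-diol (C[C@@H](O)CCO, used in excess) gives ethyl 2-{[(3R)-3-hydroxybutyl]oxy}acetate F1. Mesylation (MsCl, Et3N) gives ethyl 2-{[(3R)-3-(methanesulfonyloxy)butyl]oxy}acetate F2. KN(SiMe3)2 in THF at −78 °C then closes the oxolane by 5-exo-tet C-alkylation of the ester enolate, with inversion at the methyl-bearing carbon. The resulting cis/trans mixture (5 and 6) is equilibrated with NaOEt as in the main route, and the fallback comes back at 6.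

Step 11 (conjugate alkynylation and re-oxidation). The hindered chloro-enone may add the functionalised alkynylzinc slowly or 1,2, and stoichiometric Pd(OAc)2 may attack the enyne instead of the chloro enol ether. The fallback sets out from 22 and forms the C4–C4a bond by cross-coupling. Nucleophilic epoxidation (t-BuOOH, DBU) gives the 2,3-epoxy ketone F3. Isomerisation with Pd(PPh3)4 and Ph2PCH2CH2PPh2 gives (4R,5R,6S)-4-methyl-4,5-bis[(triethylsilyl)oxy]-6-{[(triethylsilyl)oxy]methyl}cyclohexane-1,3-dione F4. N-Chlorosuccinimide gives its 2-chloro derivative F5. Tf2O with 2,6-lutidine sulfonylates the less hindered enol oxygen to give (4S,5R,6R)-2-chloro-6-methyl-3-(trifluoromethanesulfonyloxy)-5,6-bis[(triethylsilyl)oxy]-4-{[(triethylsilyl)oxy]methyl}cyclohex-2-en-1-one F6. Sonogashira coupling with 13 (Pd(PPh3)4, copper iodide CuI, Et3N) gives the enynone with a free tertiary hydroxyl F7. Under the conditions of step 12, F7 comes back to the route at 26 and then 27.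

Step 12 (global desilylation and ring closure). Even buffered fluoride may epimerise C8a, eliminate the C8 oxygen or trigger retro-aldol cleavage before the pyran closes. The fallback sets out from 25 and separates ring closure from deprotection. Pyridinium p-toluenesulfonate in MeOH at 0 °C removes only the primary triethylsilyl and the tertiary trimethylsilyl group to give the primary alcohol F8. (Ph3P)AuNTf2 (2 mol%) in CH2Cl2 effects 6-endo cycloisomerisation to the bis(triethylsilyl)-protected isochromenone F9. Et3N·3HF in MeCN then removes the last two silyl groups, and the fallback comes back at 27.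

**Further compounds**

F1 | step 2 | ethyl 2-{[(3R)-3-hydroxybutyl]oxy}acetate | CCOC(=O)COCC[C@@H](C)O
F2 | step 2 | ethyl 2-{[(3R)-3-(methanesulfonyloxy)butyl]oxy}acetate | CCOC(=O)COCC[C@@H](C)OS(C)(=O)=O
F3 | step 11 | 2,3-epoxide of 22 (epoxy ketone, oxirane configuration not controlled) | O=C1[C@](C)(O[Si](CC)(CC)CC)[C@H](O[Si](CC)(CC)CC)[C@H](CO[Si](CC)(CC)CC)C2OC12
F4 | step 11 | (4R,5R,6S)-4-methyl-4,5-bis[(triethylsilyl)oxy]-6-{[(triethylsilyl)oxy]methyl}cyclohexane-1,3-dione | O=C1[C@](C)(O[Si](CC)(CC)CC)[C@H](O[Si](CC)(CC)CC)[C@H](CO[Si](CC)(CC)CC)C(=O)C1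
F5 | step 11 | (4R,5R,6S)-2-chloro-4-methyl-4,5-bis[(triethylsilyl)oxy]-6-{[(triethylsilyl)oxy]methyl}cyclohexane-1,3-dione | O=C1[C@](C)(O[Si](CC)(CC)CC)[C@H](O[Si](CC)(CC)CC)[C@H](CO[Si](CC)(CC)CC)C(=O)C1Cl
F6 | step 11 | (4S,5R,6R)-2-chloro-6-methyl-3-(trifluoromethanesulfonyloxy)-5,6-bis[(triethylsilyl)oxy]-4-{[(triethylsilyl)oxy]methyl}cyclohex-2-en-1-one | O=C1[C@](C)(O[Si](CC)(CC)CC)[C@H](O[Si](CC)(CC)CC)[C@H](CO[Si](CC)(CC)CC)C(OS(=O)(=O)C(F)(F)F)=C1Cl
F7 | step 11 | (4S,5R,6R)-2-chloro-3-{(3E,5S)-5-hydroxy-5-[(2S,3S)-3-methyloxolan-2-yl]hex-3-en-1-yn-1-yl}-6-methyl-5,6-bis[(triethylsilyl)oxy]-4-{[(triethylsilyl)oxy]methyl}cyclohex-2-en-1-one | O=C1[C@](C)(O[Si](CC)(CC)CC)[C@H](O[Si](CC)(CC)CC)[C@H](CO[Si](CC)(CC)CC)C(C#C/C=C/[C@](C)(O)[C@H]2OCC[C@@H]2C)=C1Cl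
F8 | step 12 | (4S,5R,6R)-2-chloro-4-(hydroxymethyl)-3-{(3E,5S)-5-hydroxy-5-[(2S,3S)-3-methyloxolan-2-yl]hex-3-en-1-yn-1-yl}-6-methyl-5,6-bis[(triethylsilyl)oxy]cyclohex-2-en-1-one | O=C1[C@](C)(O[Si](CC)(CC)CC)[C@H](O[Si](CC)(CC)CC)[C@H](CO)C(C#C/C=C/[C@](C)(O)[C@H]2OCC[C@@H]2C)=C1Cl
F9 | step 12 | (7R,8R,8aS)-5-chloro-3-{(1E,3S)-3-hydroxy-3-[(2S,3S)-3-methyloxolan-2-yl]but-1-en-1-yl}-7-methyl-7,8-bis[(triethylsilyl)oxy]-1,7,8,8a-tetrahydro-6H-isochromen-6-one | C[C@H]1CCO[C@@H]1[C@@](C)(O)/C=C/C1=CC2=C(Cl)C(=O)[C@](C)(O[Si](CC)(CC)CC)[C@H](O[Si](CC)(CC)CC)[C@@H]2CO1
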